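South, the run at 85 °C, shows J climbing in nearly equal steps: 0.231 M h⁻¹ between 1.00 h and 2.00 h, and 0.232 M h⁻¹ in the stretch before. This is a steady velocity, a zero-order stretch, read with the scatter of the readings. South-east, at 45 °C, gives a straight stretch too, at a lower 0.0869 M h⁻¹.

in all of them: Z 200 mM (held); E 27 mM
- south-east: G 0.49 M; temperature 45 °C; run made earlier
- south: G 0.73 M; temperature 85 °C; run made earlier
- grey: G 0.98 M; temperature 80 °C; time 3.0 h
- amber: G 0.98 M; temperature 60 °C; time 3.0 h
- violet: G 0.98 M; temperature 100 °C; time 3.0 h
- blue: G 0.98 M; temperature 120 °C; time 3.0 h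
- teal: G 0.98 M; temperature 50 °C; time 3.0 h

- south-east (time / h: J / %): 1.33: 22.9; 3.00: 52.5; 6.00: 85.0; 12.0: 97.4; 25.0: 102.2
- south (time / h: J / %): 0.250: 3.8; 0.500: 12.0; 1.00: 27.9; 2.00: 59.5; 4.00: 95.4

(each reading ± 1 percentage point)

- given per volume of solution although it is solid: G
- the numbers in the tables scatter with a standard deviation of 1 percentage point
- at the start none of Z is in solution
- at the start none of G is in solution
- what has only dissolved of G counts as not reacted

- ranking by amount of J, in percent of the G charged, from high to low, at 3.0 h (grey / amber / violet / blue / teal)
- the amount of J, in percent of the G charged of the flask you put first, at 3.0 h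
- the amount of J, in percent of the G charged of the flask you put last, at 3.0 h

My reckoning compares two times. Dividing the charged [G] of the new flasks by south's velocity gives 4.25 h, the clearing time: the time a charge needs at steady velocity. The other time is the 3.0 h allowed, which is shorter, so I expect 70.6% of the charge as J at south's temperature. Grey stands below that temperature and violet above it, so I put grey a little under this figure and violet a little over it, and I rank the flasks by temperature.

The forecast gives blue > violet > grey > amber > teal, with 98% first and 29% last, reading the runs as “a solution saturated with G”.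

The flasks give blue > violet > grey > amber > teal, with 84.0% in blue and 41.3% in teal; grey has 66.7% and violet 77.1%, on either side of my figure.

    Z ⇌ Q, rate k1*(csat - [Q]) (kL = 0.0270 min⁻¹)
    D + Q + E → E + J (k = 5.50 L² mol⁻² min⁻¹, Ea = 38.0 kJ mol⁻¹)
    G ⇌ D, rate k3*(cs3 - [D]) while solid is left; crystals form when [D] > cs3 (solubility = 0.570 M, k = 0.0900 min⁻¹)
    (constants at 80 °C)

In blue, half of the dissolving of G up to 3.0 h is done by 0.309 h; at 1.50 h, D holds 52.5% of the charge while [Q] stands at 0.0173 M, far below 200 mM. Blue's mean velocity of J over 3.0 h, 0.274 M h⁻¹, is under 0.324 M h⁻¹, the pace of Z crossing into a solution holding no Q. Blue left until 50 min gets 19.6% from the clearing time read at south's temperature; computed, it holds 23.0% J.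

(The runs were generated by integration for substances that don't exist, and the scatter is random.)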